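## Retrosynthetic overview

1. Target 32 comes from one global i-Bu2AlH reduction of the (E)-alkylidene γ-lactone / N-methoxy-N-methylamide 31, which releases the enal, the allylic CH2OH and the cyclopentanol together; 31 comes from an aldol condensation of the cis-fused lactone 22 with dienal 27.
2. Lactone 22 is built on the cyclopentanone of spiroketone 17 (alkylation at its only enolisable carbon, then 1,3-anti reduction directed by the tertiary OH); 17 comes from vinyl iodide 16 by Negishi methylation.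
3. Key disconnection: 16 arises in one step from monocyclic enyne 14. Gold-triggered attack of the alkene on the ynamide closes the cyclohexane while the cyclobutanol ring expands to the cyclopentanone, creating the spiro carbon, the ring CH centre and the tetrasubstituted exocyclic alkene.
4. Enabling feature: the (Z)-1-alkenylcyclobutanol of 14, held in a temporary 5-alkylidene-1,3-dioxa-2-silacyclohexane. Both cyclobutane C–C bonds flank the p-orbital of the alkene carbon that becomes the spiro atom, and the O–Si–O bridge keeps the C(Me)–O bond syn to the cyclobutanol C–O, so the single stereocentre (Sharpless epoxidation of geraniol) controls the two new ones.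
5. Ring order: cyclobutane (bought as cyclobutanone), then siladioxane (temporary), then cyclohexane and cyclopentane together in step 12, then γ-lactone (temporary, opened in step 22).

Key step: step 12

Remark: TBDPS = tert-butyldiphenylsilyl; silane 5 and boronate 25 are taken as purchasable building blocks.

## Route

Step 1
Reactants: 1 geraniol
Product: 2 (2S,3S)-2,3-epoxygeraniol
Conditions: Ti(O-i-Pr)4 (5 mol %), L-(+)-diethyl tartrate (6 mol %), t-BuOOH, 4 Å MS, CH2Cl2, −20 °C
Reagents that add atoms: tert-butyl hydroperoxide, CC(C)(C)OO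
Why: Sharpless asymmetric epoxidation, in which the L-(+)-tartrate titanium complex delivers oxygen to one face of the allylic alcohol and so sets both epoxide carbons (2S,3S), the quaternary one becoming the C(Me)OH centre of the target.

Step 2
Reactants: 2 (2S,3S)-2,3-epoxygeraniol
Product: 3 (2R,3S)-2-(chloromethyl)-3-methyl-3-(4-methylpent-3-en-1-yl)oxirane
Conditions: PPh3, CCl4, NaHCO3, reflux
Reagents that add atoms: carbon tetrachloride, ClC(Cl)(Cl)Cl
Why: Appel chlorination of the primary alcohol under neutral conditions leaves the epoxide and both stereocentres untouched.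

Step 3
Reactants: 3 (2R,3S)-2-(chloromethyl)-3-methyl-3-(4-methylpent-3-en-1-yl)oxirane
Product: 4 (3S)-3,7-dimethyloct-6-en-1-yn-3-ol
Conditions: n-BuLi (3.2 equiv), THF, −40 → 0 °C; aq. NH4Cl
Reagents that add atoms: none
Why: Base-induced double elimination of a 2,3-epoxy chloride (epoxide-opening β-elimination, then dehydrochlorination) gives the tertiary propargylic alcohol with retention, because the C–O bond at the quaternary carbon is never broken.

Step 4
Reactants: 4 (3S)-3,7-dimethyloct-6-en-1-yn-3-ol; 5 tert-butyl(3-bromopropoxy)diphenylsilane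
Product: 6 (6S)-1-(TBDPS-oxy)-6,10-dimethylundec-9-en-4-yn-6-ol
Conditions: n-BuLi (2.1 equiv), THF, −78 → 0 °C; then 5, DMPU, 0 °C → rt
Reagents that add atoms: none
Why: SN2 alkylation of the dilithio alkoxide–acetylide occurs at carbon, since the hindered tertiary alkoxide is a poor nucleophile.

Step 5
Reactants: 6 (6S)-1-(TBDPS-oxy)-6,10-dimethylundec-9-en-4-yn-6-ol
Product: 7 (4Z,6S)-1-(TBDPS-oxy)-6,10-dimethyl-5-(tributylstannyl)undeca-4,9-dien-6-ol
Conditions: Bu3SnH (1.1 equiv), [Cp*RuCl]4 (2 mol %), CH2Cl2, rt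
Reagents that add atoms: tributyltin hydride, CCCC[SnH](CCCC)CCCC
Why: Hydroxyl-directed ruthenium-catalysed trans-hydrostannation places tin on the alkyne carbon next to the carbinol and hydrogen trans to it, so the chain ends cis to tin (Z) as step 12 requires.

Step 6
Reactants: 7 (4Z,6S)-1-(TBDPS-oxy)-6,10-dimethyl-5-(tributylstannyl)undeca-4,9-dien-6-ol
Product: 8 (4Z,6S)-1-(TBDPS-oxy)-5-iodo-6,10-dimethylundeca-4,9-dien-6-ol
Conditions: I2 (1.05 equiv), CH2Cl2, −78 °C; aq. Na2S2O3
Reagents that add atoms: iodine, II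
Why: Iododestannylation proceeds with retention of alkene geometry and should be much faster at −78 °C than iodoetherification of the remote alkene.

Step 7
Reactants: 8 (4Z,6S)-1-(TBDPS-oxy)-5-iodo-6,10-dimethylundeca-4,9-dien-6-ol; 9 cyclobutanone
Product: 10 1-[(4Z,6S)-1-(TBDPS-oxy)-6-hydroxy-6,10-dimethylundeca-4,9-dien-5-yl]cyclobutan-1-ol
Conditions: t-BuLi (3.2 equiv), Et2O, −78 °C; then 9, −78 → −20 °C
Reagents that add atoms: none
Why: Iodine–lithium exchange with retention, then 1,2-addition of the alkenyllithium to the strained ketone, forms no stereocentre and leaves the chain cis to the new cyclobutanol carbon.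

Step 8
Reactants: 10 1-[(4Z,6S)-1-(TBDPS-oxy)-6-hydroxy-6,10-dimethylundeca-4,9-dien-5-yl]cyclobutan-1-ol
Product: 11 (8S,9Z)-9-[4-(TBDPS-oxy)butylidene]-8-methyl-8-(4-methylpent-3-en-1-yl)-6,6-di(propan-2-yl)-5,7-dioxa-6-silaspiro[3.5]nonane
Conditions: i-Pr2Si(OTf)2, 2,6-lutidine, CH2Cl2, 0 °C → rt
Reagents that add atoms: diisopropylsilyl bis(trifluoromethanesulfonate), CC(C)[Si](OS(=O)(=O)C(F)(F)F)(OS(=O)(=O)C(F)(F)F)C(C)C
Why: Cyclic silylene formation on the 1,3-diol protects both tertiary alcohols and installs the six-membered ring that fixes the conformation used in step 12.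

Step 9
Reactants: 11 (8S,9Z)-9-[4-(TBDPS-oxy)butylidene]-8-methyl-8-(4-methylpent-3-en-1-yl)-6,6-di(propan-2-yl)-5,7-dioxa-6-silaspiro[3.5]nonane
Product: 12 3-[(8S,9Z)-9-[4-(TBDPS-oxy)butylidene]-8-methyl-6,6-di(propan-2-yl)-5,7-dioxa-6-silaspiro[3.5]nonan-8-yl]propanal
Conditions: OsO4 (2 mol %), NaIO4, 2,6-lutidine, dioxane/H2O, rt
Reagents that add atoms: osmium tetroxide (oxygen carrier), O=[Os](=O)(=O)=O; sodium periodate (terminal oxidant), [Na+].[O-]I(=O)(=O)=O
Why: Lemieux–Johnson cleavage should touch only the unhindered, electron-rich prenyl alkene, because the ring alkylidene is flanked by two fully substituted, oxygen-bearing carbons.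

Step 10
Reactants: 12 3-[(8S,9Z)-9-[4-(TBDPS-oxy)butylidene]-8-methyl-6,6-di(propan-2-yl)-5,7-dioxa-6-silaspiro[3.5]nonan-8-yl]propanal
Product: 13 (8S,9Z)-9-[4-(TBDPS-oxy)butylidene]-8-(4,4-dibromobut-3-en-1-yl)-8-methyl-6,6-di(propan-2-yl)-5,7-dioxa-6-silaspiro[3.5]nonane
Conditions: CBr4, PPh3, Et3N, CH2Cl2, 0 °C
Reagents that add atoms: carbon tetrabromide, BrC(Br)(Br)Br
Why: Corey–Fuchs dibromo-olefination of the aldehyde runs under buffered, non-acidic conditions that the silylene and the silyl ether tolerate.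

Step 11
Reactants: 13 (8S,9Z)-9-[4-(TBDPS-oxy)butylidene]-8-(4,4-dibromobut-3-en-1-yl)-8-methyl-6,6-di(propan-2-yl)-5,7-dioxa-6-silaspiro[3.5]nonane
Product: 14 5-[(8S,9Z)-9-[4-(TBDPS-oxy)butylidene]-8-methyl-6,6-di(propan-2-yl)-5,7-dioxa-6-silaspiro[3.5]nonan-8-yl]-N-methoxy-N-methylpent-2-ynamide
Conditions: n-BuLi (2.1 equiv), THF, −78 °C; then ClC(O)N(OMe)Me, −78 → 0 °C
Reagents that add atoms: N-methoxy-N-methylcarbamoyl chloride, CON(C)C(Cl)=O
Why: The second stage of the Corey–Fuchs sequence (bromine–lithium exchange and Fritsch–Buttenberg–Wiechell rearrangement) gives the lithium acetylide, which is acylated in the same flask to the ynamide that serves as a masked enal.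

Step 12
Reactants: 14 5-[(8S,9Z)-9-[4-(TBDPS-oxy)butylidene]-8-methyl-6,6-di(propan-2-yl)-5,7-dioxa-6-silaspiro[3.5]nonan-8-yl]-N-methoxy-N-methylpent-2-ynamide
Product: 16 (2E)-2-[(5R,6S,10S)-10-[3-(TBDPS-oxy)propyl]-6-hydroxy-6-methyl-1-oxospiro[4.5]decan-9-ylidene]-2-iodo-N-methoxy-N-methylacetamide, via N-silylsuccinimide ketone 15 (not isolated)
Conditions: [(t-Bu)2(2-biphenylyl)P]Au(NCMe)SbF6 (5 mol %), N-iodosuccinimide (1.2 equiv), CH2Cl2, −20 °C → rt, dark; then HF·pyridine, pyridine, THF, 0 °C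
Reagents that add atoms: N-iodosuccinimide, O=C1CCC(=O)N1I
Why: Proposed new method: cationic monovalent gold activates the ynamide at its β-carbon and the CH terminus of the exocyclic alkene attacks it anti to gold (6-exo-dig for the alkyne, closing the cyclohexane), while the cyclobutane C–C bond anti to the new bond shifts to the emerging tertiary cation (1,2-shift, spiro-mode ring expansion of cyclobutanol to cyclopentanone driven by strain release) and the silyl oxocarbenium is desilylated by succinimide; N-iodosuccinimide then iododeaurates the vinylgold with retention, leaving iodine trans and the amide cis to the ring CH. The closest known reactions are gold-catalysed and iodonium-induced carbocyclisation/pinacol cascades of 3-silyloxy-1,5-enynes and Prins–pinacol ring expansions of 1-alkenylcyclobutanol silyl ethers. The siladioxane ring holds the C(Me)–O bond in the alkene plane, so the tether can reach the alkene only through a chair with that oxygen equatorial and the methyl axial, which fixes the spiro carbon relative to the existing carbinol centre (carbonyl carbon syn to O, migrating CH2 anti). The ring CH centre follows from anti addition across the Z-alkene, which puts the silyloxypropyl chain equatorial and cis to the former cyclobutanol carbon. The step needs 6-exo closure over 7-endo and 5-exo (secured by the conjugate polarisation of the ynamide and by the tertiary, strain-assisted cation) and gold–alkyne activation faster than iodonium attack on the alkene (the alkene is hindered and deactivated by two allylic C–O bonds).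

Step 13
Reactants: 16 (2E)-2-[(5R,6S,10S)-10-[3-(TBDPS-oxy)propyl]-6-hydroxy-6-methyl-1-oxospiro[4.5]decan-9-ylidene]-2-iodo-N-methoxy-N-methylacetamide
Product: 17 (2Z)-2-[(5R,6S,10R)-10-[3-(TBDPS-oxy)propyl]-6-hydroxy-6-methyl-1-oxospiro[4.5]decan-9-ylidene]-N-methoxy-N-methylpropanamide
Conditions: MeZnCl (3 equiv), Pd(PPh3)4 (5 mol %), THF, 45 °C
Reagents that add atoms: methylzinc chloride, C[Zn]Cl
Why: Negishi coupling (oxidative addition of zerovalent palladium to the α-iodo enamide, transmetalation, reductive elimination) replaces iodine by methyl with retention, so the amide carbon stays cis to the ring CH.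

Step 14
Reactants: 17 (2Z)-2-[(5R,6S,10R)-10-[3-(TBDPS-oxy)propyl]-6-hydroxy-6-methyl-1-oxospiro[4.5]decan-9-ylidene]-N-methoxy-N-methylpropanamide
Product: 18 (2Z)-2-[(5R,6S,10R)-10-[3-(TBDPS-oxy)propyl]-6-methyl-1-oxo-6-(trimethylsilyloxy)spiro[4.5]decan-9-ylidene]-N-methoxy-N-methylpropanamide
Conditions: 1-(trimethylsilyl)imidazole, CH2Cl2, rt
Reagents that add atoms: 1-(trimethylsilyl)imidazole, C[Si](C)(C)n1ccnc1
Why: Neutral silylation of the tertiary alcohol blocks retro-aldol opening of the β-hydroxy ketone under base and adds bulk to the face of the cyclopentanone that must stay free in step 15.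

Step 15
Reactants: 18 (2Z)-2-[(5R,6S,10R)-10-[3-(TBDPS-oxy)propyl]-6-methyl-1-oxo-6-(trimethylsilyloxy)spiro[4.5]decan-9-ylidene]-N-methoxy-N-methylpropanamide
Product: 20 methyl 2-[(2S,5R,6S,10R)-10-[3-(TBDPS-oxy)propyl]-6-hydroxy-9-[(2Z)-1-[methoxy(methyl)amino]-1-oxopropan-2-ylidene]-6-methyl-1-oxospiro[4.5]decan-2-yl]acetate, via O-silylated keto ester 19 (not isolated)
Conditions: LiN(i-Pr)2 (1.15 equiv), THF, −78 °C; BrCH2CO2Me, DMPU, −78 → −30 °C; then 1 M HCl, THF, 0 °C
Reagents that add atoms: methyl bromoacetate, COC(=O)CBr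
Why: Kinetic enolate alkylation at the only enolisable carbon, where the electrophile should enter the cyclopentanone face anti to the C(Me)(OSiMe3) carbon (syn to the ring CH) and set the new centre as the expected more stable epimer of an epimerisable position; the acid work-up frees the tertiary OH.

Step 16
Reactants: 20 methyl 2-[(2S,5R,6S,10R)-10-[3-(TBDPS-oxy)propyl]-6-hydroxy-9-[(2Z)-1-[methoxy(methyl)amino]-1-oxopropan-2-ylidene]-6-methyl-1-oxospiro[4.5]decan-2-yl]acetate
Product: 22 (2Z)-2-[(1S,2S,6R,3a'S,6a'R)-6-[3-(TBDPS-oxy)propyl]-2-hydroxy-2-methyl-2'-oxohexahydrospiro[cyclohexane-1,6'-cyclopenta[b]furan]-5-ylidene]-N-methoxy-N-methylpropanamide, via hydroxy ester 21 (not isolated)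
Conditions: Me4NBH(OAc)3, MeCN/AcOH, −20 °C → rt; then PPTS (cat.), toluene, 60 °C
Reagents that add atoms: none
Why: Evans–Saksena reduction, in which boron bound to the tertiary alkoxide delivers hydride to the ketone face syn to that oxygen, should give the 1,3-anti diol with the new OH cis to the acetate arm, and only this cis-hydroxy ester can close the cis-fused γ-lactone.

Step 17
Reactants: 23 6-methylhept-5-en-2-one
Product: 24 6-methylhepta-1,5-dien-2-yl trifluoromethanesulfonate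
Conditions: LiN(i-Pr)2, THF, −78 °C; PhNTf2, −78 → 0 °C
Reagents that add atoms: N-phenylbis(trifluoromethanesulfonimide), O=S(=O)(N(c1ccccc1)S(=O)(=O)C(F)(F)F)C(F)(F)F
Why: Kinetic deprotonation of the methyl ketone at the methyl group and O-triflation give the terminal enol triflate.

Step 18
Reactants: 24 6-methylhepta-1,5-dien-2-yl trifluoromethanesulfonate; 25 (E)-2-(3,3-diethoxyprop-1-en-1-yl)-4,4,5,5-tetramethyl-1,3,2-dioxaborolane
Product: 27 (2E)-8-methyl-4-methylidenenona-2,7-dienal, via dienal diethyl acetal 26 (not isolated)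
Conditions: Pd(PPh3)4 (3 mol %), K3PO4, dioxane/H2O, 60 °C; then 1 M HCl, THF, 0 °C
Reagents that add atoms: water, O
Why: Suzuki–Miyaura coupling transfers the E-alkenyl group with retention, and brief acid hydrolysis of the allylic acetal releases the dienal.

Step 19
Reactants: 22 (2Z)-2-[(1S,2S,6R,3a'S,6a'R)-6-[3-(TBDPS-oxy)propyl]-2-hydroxy-2-methyl-2'-oxohexahydrospiro[cyclohexane-1,6'-cyclopenta[b]furan]-5-ylidene]-N-methoxy-N-methylpropanamide; 27 (2E)-8-methyl-4-methylidenenona-2,7-dienal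
Product: 28 β-hydroxy lactone (22 carrying a 1-hydroxy-(2E)-8-methyl-4-methylidenenona-2,7-dien-1-yl group on the lactone α-carbon; epimers at the two new carbons)
Conditions: LiN(i-Pr)2 (2.2 equiv), THF, −78 °C; then 27, −78 °C
Reagents that add atoms: none
Why: Aldol addition of the lactone lithium enolate (the second equivalent of base covers the tertiary OH) occurs 1,2 at the enal at low temperature, and the two new centres are removed in step 20.

Step 20
Reactants: 28 β-hydroxy lactone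
Product: 30 (E)-alkylidene lactone (22 with the lactone α-carbon doubly bonded to the (2E)-8-methyl-4-methylidenenona-2,7-dien-1-ylidene chain; chain cis to the ring-fusion CH), via allylic mesylate 29 (not isolated)
Conditions: MsCl, Et3N, CH2Cl2, 0 °C; then DBU, rt
Reagents that add atoms: none
Why: Mesylation and E1cB elimination should give the E-alkylidene lactone, the usual more stable isomer with the chain anti to the lactone carbonyl, which is the geometry of the side-chain trisubstituted alkene of the target.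

Step 21
Reactants: 30 (E)-alkylidene lactone
Product: 31 (E)-alkylidene lactone with free 3-hydroxypropyl chain
Conditions: Bu4NF, AcOH, THF, rt
Reagents that add atoms: none
Why: Buffered fluoride desilylation removes the primary silyl ether before the final reduction, so the target itself never meets fluoride or acid.

Step 22
Reactants: 31 (E)-alkylidene lactone with free 3-hydroxypropyl chain
Product: 32 28-deacetylbelamcandal
Conditions: i-Bu2AlH (excess), CH2Cl2, −78 → 0 °C; aq. potassium sodium tartrate (KNaC4H4O6)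
Reagents that add atoms: none
Why: i-Bu2AlH reduces the α-alkylidene lactone 1,2 to the allylic alcohol and the cyclopentanol (already cis to the side chain), while the N-methoxy-N-methylamide stops at the chelated tetrahedral aluminate and gives the Z-enal on work-up, so no stereocentre or alkene geometry changes.

## Compound list

1 | geraniol, (2E)-3,7-dimethylocta-2,6-dien-1-ol | CC(C)=CCC/C(C)=C/CO | starting material
2 | (2S,3S)-2,3-epoxygeraniol | CC(C)=CCC[C@]1(C)O[C@H]1CO | intermediate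
3 | (2R,3S)-2-(chloromethyl)-3-methyl-3-(4-methylpent-3-en-1-yl)oxirane | CC(C)=CCC[C@]1(C)O[C@H]1CCl | intermediate
4 | (3S)-3,7-dimethyloct-6-en-1-yn-3-ol | CC(C)=CCC[C@](C)(O)C#C | intermediate
5 | tert-butyl(3-bromopropoxy)diphenylsilane | BrCCCO[Si](c1ccccc1)(c1ccccc1)C(C)(C)C | starting material
6 | (6S)-1-(TBDPS-oxy)-6,10-dimethylundec-9-en-4-yn-6-ol | CC(C)=CCC[C@](C)(O)C#CCCCO[Si](c1ccccc1)(c1ccccc1)C(C)(C)C | intermediate
7 | (4Z,6S)-1-(TBDPS-oxy)-6,10-dimethyl-5-(tributylstannyl)undeca-4,9-dien-6-ol | CC(C)=CCC[C@](C)(O)/C(=C/CCCO[Si](c1ccccc1)(c1ccccc1)C(C)(C)C)[Sn](CCCC)(CCCC)CCCC | intermediate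
8 | (4Z,6S)-1-(TBDPS-oxy)-5-iodo-6,10-dimethylundeca-4,9-dien-6-ol | CC(C)=CCC[C@](C)(O)/C(I)=C/CCCO[Si](c1ccccc1)(c1ccccc1)C(C)(C)C | intermediate
9 | cyclobutanone | O=C1CCC1 | starting material
10 | 1-[(4Z,6S)-1-(TBDPS-oxy)-6-hydroxy-6,10-dimethylundeca-4,9-dien-5-yl]cyclobutan-1-ol | CC(C)=CCC[C@](C)(O)/C(=C/CCCO[Si](c1ccccc1)(c1ccccc1)C(C)(C)C)C1(O)CCC1 | intermediate
11 | (8S,9Z)-9-[4-(TBDPS-oxy)butylidene]-8-methyl-8-(4-methylpent-3-en-1-yl)-6,6-di(propan-2-yl)-5,7-dioxa-6-silaspiro[3.5]nonane | CC(C)=CCC[C@]1(C)O[Si](C(C)C)(C(C)C)OC2(CCC2)\C1=C/CCCO[Si](c3ccccc3)(c3ccccc3)C(C)(C)C | intermediate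
12 | 3-[(8S,9Z)-9-[4-(TBDPS-oxy)butylidene]-8-methyl-6,6-di(propan-2-yl)-5,7-dioxa-6-silaspiro[3.5]nonan-8-yl]propanal | O=CCC[C@]1(C)O[Si](C(C)C)(C(C)C)OC2(CCC2)\C1=C/CCCO[Si](c3ccccc3)(c3ccccc3)C(C)(C)C | intermediate
13 | (8S,9Z)-9-[4-(TBDPS-oxy)butylidene]-8-(4,4-dibromobut-3-en-1-yl)-8-methyl-6,6-di(propan-2-yl)-5,7-dioxa-6-silaspiro[3.5]nonane | BrC(Br)=CCC[C@]1(C)O[Si](C(C)C)(C(C)C)OC2(CCC2)\C1=C/CCCO[Si](c3ccccc3)(c3ccccc3)C(C)(C)C | intermediate
14 | 5-[(8S,9Z)-9-[4-(TBDPS-oxy)butylidene]-8-methyl-6,6-di(propan-2-yl)-5,7-dioxa-6-silaspiro[3.5]nonan-8-yl]-N-methoxy-N-methylpent-2-ynamide | CON(C)C(=O)C#CCC[C@]1(C)O[Si](C(C)C)(C(C)C)OC2(CCC2)\C1=C/CCCO[Si](c3ccccc3)(c3ccccc3)C(C)(C)C | intermediate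
15 | N-silylsuccinimide ketone (16 with the tertiary oxygen carrying Si(i-Pr)2(N-succinimidyl)) | C1CC[C@]2([C@H](CCCO[Si](c3ccccc3)(c3ccccc3)C(C)(C)C)/C(=C(/I)C(=O)N(C)OC)CC[C@]2(C)O[Si](C(C)C)(C(C)C)N4C(=O)CCC4=O)C1=O | intermediate
16 | (2E)-2-[(5R,6S,10S)-10-[3-(TBDPS-oxy)propyl]-6-hydroxy-6-methyl-1-oxospiro[4.5]decan-9-ylidene]-2-iodo-N-methoxy-N-methylacetamide | C1CC[C@]2([C@H](CCCO[Si](c3ccccc3)(c3ccccc3)C(C)(C)C)/C(=C(/I)C(=O)N(C)OC)CC[C@]2(C)O)C1=O | intermediate
17 | (2Z)-2-[(5R,6S,10R)-10-[3-(TBDPS-oxy)propyl]-6-hydroxy-6-methyl-1-oxospiro[4.5]decan-9-ylidene]-N-methoxy-N-methylpropanamide | C1CC[C@]2([C@H](CCCO[Si](c3ccccc3)(c3ccccc3)C(C)(C)C)/C(=C(/C)C(=O)N(C)OC)CC[C@]2(C)O)C1=O | intermediate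
18 | (2Z)-2-[(5R,6S,10R)-10-[3-(TBDPS-oxy)propyl]-6-methyl-1-oxo-6-(trimethylsilyloxy)spiro[4.5]decan-9-ylidene]-N-methoxy-N-methylpropanamide | C1CC[C@]2([C@H](CCCO[Si](c3ccccc3)(c3ccccc3)C(C)(C)C)/C(=C(/C)C(=O)N(C)OC)CC[C@]2(C)O[Si](C)(C)C)C1=O | intermediate
19 | O-silylated keto ester (20 as its tertiary trimethylsilyl ether) | COC(=O)C[C@@H]1CC[C@]2([C@H](CCCO[Si](c3ccccc3)(c3ccccc3)C(C)(C)C)/C(=C(/C)C(=O)N(C)OC)CC[C@]2(C)O[Si](C)(C)C)C1=O | intermediate
20 | methyl 2-[(2S,5R,6S,10R)-10-[3-(TBDPS-oxy)propyl]-6-hydroxy-9-[(2Z)-1-[methoxy(methyl)amino]-1-oxopropan-2-ylidene]-6-methyl-1-oxospiro[4.5]decan-2-yl]acetate | COC(=O)C[C@@H]1CC[C@]2([C@H](CCCO[Si](c3ccccc3)(c3ccccc3)C(C)(C)C)/C(=C(/C)C(=O)N(C)OC)CC[C@]2(C)O)C1=O | intermediate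
21 | hydroxy ester, methyl 2-[(1R,2S,5S,6S,10R)-10-[3-(TBDPS-oxy)propyl]-1,6-dihydroxy-9-[(2Z)-1-[methoxy(methyl)amino]-1-oxopropan-2-ylidene]-6-methylspiro[4.5]decan-2-yl]acetate | COC(=O)C[C@@H]1CC[C@]2([C@H](CCCO[Si](c3ccccc3)(c3ccccc3)C(C)(C)C)/C(=C(/C)C(=O)N(C)OC)CC[C@]2(C)O)[C@@H]1O | intermediate
22 | (2Z)-2-[(1S,2S,6R,3a'S,6a'R)-6-[3-(TBDPS-oxy)propyl]-2-hydroxy-2-methyl-2'-oxohexahydrospiro[cyclohexane-1,6'-cyclopenta[b]furan]-5-ylidene]-N-methoxy-N-methylpropanamide | O=C1C[C@@H]2CC[C@]3([C@H](CCCO[Si](c4ccccc4)(c4ccccc4)C(C)(C)C)/C(=C(/C)C(=O)N(C)OC)CC[C@]3(C)O)[C@@H]2O1 | intermediate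
23 | 6-methylhept-5-en-2-one | CC(=O)CCC=C(C)C | starting material
24 | 6-methylhepta-1,5-dien-2-yl trifluoromethanesulfonate | C=C(OS(=O)(=O)C(F)(F)F)CCC=C(C)C | intermediate
25 | (E)-2-(3,3-diethoxyprop-1-en-1-yl)-4,4,5,5-tetramethyl-1,3,2-dioxaborolane | CCOC(OCC)/C=C/B1OC(C)(C)C(C)(C)O1 | starting material
26 | (2E)-1,1-diethoxy-8-methyl-4-methylidenenona-2,7-diene | CCOC(OCC)/C=C/C(=C)CCC=C(C)C | intermediate
27 | (2E)-8-methyl-4-methylidenenona-2,7-dienal | O=C/C=C/C(=C)CCC=C(C)C | intermediate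
28 | β-hydroxy lactone (22 with a 1-hydroxy-(2E)-8-methyl-4-methylidenenona-2,7-dien-1-yl group on the lactone α-carbon; epimers at the two new carbons) | O=C1C(C(O)/C=C/C(=C)CCC=C(C)C)[C@@H]2CC[C@]3([C@H](CCCO[Si](c4ccccc4)(c4ccccc4)C(C)(C)C)/C(=C(/C)C(=O)N(C)OC)CC[C@]3(C)O)[C@@H]2O1 | intermediate
29 | allylic mesylate of 28 | O=C1C(C(OS(C)(=O)=O)/C=C/C(=C)CCC=C(C)C)[C@@H]2CC[C@]3([C@H](CCCO[Si](c4ccccc4)(c4ccccc4)C(C)(C)C)/C(=C(/C)C(=O)N(C)OC)CC[C@]3(C)O)[C@@H]2O1 | intermediate
30 | (E)-alkylidene lactone (22 with the lactone α-carbon doubly bonded to the (2E)-8-methyl-4-methylidenenona-2,7-dien-1-ylidene chain; exocyclic C=C E) | O=C1/C(=C/C=C/C(=C)CCC=C(C)C)[C@@H]2CC[C@]3([C@H](CCCO[Si](c4ccccc4)(c4ccccc4)C(C)(C)C)/C(=C(/C)C(=O)N(C)OC)CC[C@]3(C)O)[C@@H]2O1 | intermediate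
31 | (E)-alkylidene lactone with free 3-hydroxypropyl chain (30 without the silyl group) | O=C1/C(=C/C=C/C(=C)CCC=C(C)C)[C@@H]2CC[C@]3([C@H](CCCO)/C(=C(/C)C(=O)N(C)OC)CC[C@]3(C)O)[C@@H]2O1 | intermediate
32 | 28-deacetylbelamcandal | C=C(/C=C/C=C(/CO)[C@@H]1CC[C@]2([C@H](CCCO)/C(=C(/C)C=O)CC[C@]2(C)O)[C@@H]1O)CCC=C(C)C | target

## Step count and risks

Total step count: 22. Longest linear sequence: 20 steps (steps 1–16 and 19–22, from geraniol); steps 17 and 18 make dienal 27.

Steps most likely to fail: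

Step 12 (proposed new method). The electron-poor alkyne may be activated too slowly, so that iodonium attack on the alkene, protodeauration in place of iodination, or loss of catalyst turnover takes over; the 7-endo mode is a lesser risk. The fallback uses the known Prins–pinacol cascade and sets out from aldehyde 12. SnCl4 in CH2Cl2 at −78 °C, then HF·pyridine, should close the same chair and expand the cyclobutanol to give the 9-hydroxy spiroketone F1. Dess–Martin oxidation gives the spiro diketone F2. CH2=C(CH3)MgBr with CeCl3 at −78 °C is expected to add to the less hindered cyclohexanone and give the tertiary allylic alcohol F3. Pyridinium chlorochromate, (C5H5NH)[CrO3Cl], brings about the Babler–Dauben oxidative transposition to the enal F4; the isomer with the formyl group next to the ring CH would be secured by separation or iodine-catalysed equilibration. Pinnick oxidation (NaClO2, NaH2PO4, 2-methyl-2-butene) gives the acid F5, and coupling with MeNHOMe·HCl and EDC returns to amide 17.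

Step 15. Poor facial selectivity in the enolate alkylation, or retro-aldol opening if the silyl ether is lost, would give the wrong epimer at the acetate-bearing carbon. The fallback sets out from ketone 17 and builds the lactone by C–H insertion. Evans–Saksena reduction gives the anti diol F6. BrCH2COBr and pyridine acylate only the secondary OH to give the bromoacetate F7. TsNHNHTs and DBU convert it into the diazoacetate F8. Rh2(OAc)4 then inserts the carbenoid into the adjacent ring CH2 (1,5-insertion, which can only give the cis-fused γ-lactone) and returns to lactone 22.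

Step 22. The aldehyde-level aluminate may collapse and be over-reduced, or the lactone may stop at the lactol. The fallback separates the two reductions and sets out from 31. Cp2Zr(H)Cl in THF reduces only the amide and gives the enal lactone F9. CH(OMe)3 with PPTS in MeOH gives the dimethyl acetal F10. i-Bu2AlH then reduces the lactone to the acetal diol F11, and wet oxalic acid on silica hydrolyses the allylic acetal to reach 32.

## Further compounds

F1 | step 12 | (5R,6S,9S,10S)-10-[3-(TBDPS-oxy)propyl]-6,9-dihydroxy-6-methylspiro[4.5]decan-1-one | C1CC[C@]2([C@H](CCCO[Si](c3ccccc3)(c3ccccc3)C(C)(C)C)[C@@H](O)CC[C@]2(C)O)C1=O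
F2 | step 12 | (5R,6S,10S)-10-[3-(TBDPS-oxy)propyl]-6-hydroxy-6-methylspiro[4.5]decane-1,9-dione | C1CC[C@]2([C@H](CCCO[Si](c3ccccc3)(c3ccccc3)C(C)(C)C)C(=O)CC[C@]2(C)O)C1=O
F3 | step 12 | (5R,6S,10S)-10-[3-(TBDPS-oxy)propyl]-6,9-dihydroxy-6-methyl-9-(prop-1-en-2-yl)spiro[4.5]decan-1-one (C-9 epimers) | C1CC[C@]2([C@H](CCCO[Si](c3ccccc3)(c3ccccc3)C(C)(C)C)C(O)(C(C)=C)CC[C@]2(C)O)C1=O
F4 | step 12 | (2Z)-2-[(5R,6S,10R)-10-[3-(TBDPS-oxy)propyl]-6-hydroxy-6-methyl-1-oxospiro[4.5]decan-9-ylidene]propanal | C1CC[C@]2([C@H](CCCO[Si](c3ccccc3)(c3ccccc3)C(C)(C)C)/C(=C(/C)C=O)CC[C@]2(C)O)C1=O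
F5 | step 12 | (2Z)-2-[(5R,6S,10R)-10-[3-(TBDPS-oxy)propyl]-6-hydroxy-6-methyl-1-oxospiro[4.5]decan-9-ylidene]propanoic acid | C1CC[C@]2([C@H](CCCO[Si](c3ccccc3)(c3ccccc3)C(C)(C)C)/C(=C(/C)C(=O)O)CC[C@]2(C)O)C1=O
F6 | step 15 | (2Z)-2-[(1R,5S,6S,10R)-10-[3-(TBDPS-oxy)propyl]-1,6-dihydroxy-6-methylspiro[4.5]decan-9-ylidene]-N-methoxy-N-methylpropanamide | C1CC[C@]2([C@H](CCCO[Si](c3ccccc3)(c3ccccc3)C(C)(C)C)/C(=C(/C)C(=O)N(C)OC)CC[C@]2(C)O)[C@@H]1O
F7 | step 15 | bromoacetate of F6 at the secondary hydroxyl | C1CC[C@]2([C@H](CCCO[Si](c3ccccc3)(c3ccccc3)C(C)(C)C)/C(=C(/C)C(=O)N(C)OC)CC[C@]2(C)O)[C@@H]1OC(=O)CBr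
F8 | step 15 | diazoacetate of F6 at the secondary hydroxyl | C1CC[C@]2([C@H](CCCO[Si](c3ccccc3)(c3ccccc3)C(C)(C)C)/C(=C(/C)C(=O)N(C)OC)CC[C@]2(C)O)[C@@H]1OC(=O)C=[N+]=[N-]
F9 | step 22 | enal lactone (31 with the amide replaced by CHO) | O=C1/C(=C/C=C/C(=C)CCC=C(C)C)[C@@H]2CC[C@]3([C@H](CCCO)/C(=C(/C)C=O)CC[C@]3(C)O)[C@@H]2O1
F10 | step 22 | dimethyl acetal of F9 | O=C1/C(=C/C=C/C(=C)CCC=C(C)C)[C@@H]2CC[C@]3([C@H](CCCO)/C(=C(/C)C(OC)OC)CC[C@]3(C)O)[C@@H]2O1
F11 | step 22 | dimethyl acetal of 32 | OC/C(=C/C=C/C(=C)CCC=C(C)C)[C@@H]1CC[C@]2([C@H](CCCO)/C(=C(/C)C(OC)OC)CC[C@]2(C)O)[C@@H]1O
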